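## Structural features

The target is a depside without stereocentres: two benzene rings, A and B, each with six substituents, are joined by one aryl ester bond from the carbonyl carbon on C1' of ring B to the oxygen on C4 of ring A. Ring A (C1 CO2CH3, C2 OH, C3 CH3, C4 O-acyl, C5 CH3, C6 CH3) is a methyl salicylate whose C2 hydroxyl is hydrogen-bonded to the ester carbonyl, while the C4 oxygen lies between two methyl groups. Ring B (C1' C=O, C2' CH3, C3' Cl, C4' OH, C5' CH3, C6' OCH3) carries its carboxyl carbon between a methyl and a methoxy group, so the acid is di-ortho-substituted and the ester link unites two hindered partners. The fragile parts are the aryl ester (opened or transposed by hydroxide, alkoxide or a free phenoxide), the methyl ester, and the electron-rich phenols, which over-halogenate and oxidise easily. The real difficulty is the regiocontrolled assembly of fully substituted ring B, with two different oxygen functions and one chlorine at a defined carbon, followed by acylation of the correct hydroxyl of ring A. The key step exploits the contiguous triad C6'(OCH3)–C1'(CO)–C2'(CH3), which is what remains when a 3-methoxyaryne spanning C1'–C2' accepts a carbon nucleophile at C2' and a carbon electrophile at C1'. C3' stays C–H until the last step, so nothing on that flank competes with the methoxy group during the aryne addition, and it is then the only aromatic C–H left for chlorination.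

## Logic of the disconnections

20 to 19: the C3'–Cl bond is cut first. In 19 this carbon is the only aromatic C–H of the molecule, ortho to the free C4' hydroxyl and para to the methoxy group, so a late electrophilic chlorination needs no regiocontrol. Introducing chlorine earlier would put a second inductive director next to the aryne. The forward step must stop at monochlorination and leave ring A alone.

19 to 18: the O–Si bond on the C4' oxygen is cut. The silyl ether keeps this oxygen distinct from the methoxy oxygen and inert to organomagnesium reagents. Its removal must not generate a free phenoxide long enough to attack the depside ester.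

18 to 11 and 16: the ester bond between the C1' carbonyl and the C4 oxygen is cut. This halves the molecule into two benzene building blocks of similar size. The forward step must acylate a hydroxyl flanked by two methyl groups with a di-ortho-substituted acid, and must choose the C4 hydroxyl over the chelated C2 hydroxyl.

11 to 7: the C2'–CH3 and C1'–CO2H bonds are cut together. Both carbon substituents are traced to a methyl nucleophile and carbon dioxide adding across an aryne, so the two most crowded C–C bonds of ring B form in one operation and the acid is obtained free. The forward step needs the nucleophile to go to C2' only, and needs methyl rather than the exchange reagent's alkyl group to be transferred.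

7 to 6 to 5: the O–S bond of the sulfonate and the C–I bond are cut. This leaves a phenol whose hydroxyl marks C2' and whose neighbouring C–H marks C1'. The iodination must select the ortho position on the methoxy side over the one next to the silyl ether.

5 to 3 (through 4): the C2'–O bond is cut back to a C–H bond. In 3 this is the only ring C–H without an ortho substituent, which is the pattern sterically governed C–H borylation selects. The forward step must oxidise the C–B bond without harming the silyl ether.

3 to 2 to 1: the O–Si and O–CH3 bonds are cut, leading to a symmetrical diol. The only demand is to stop the alkylation at the mono-ether.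

16 to 14 to 12 (through 15 and 13): the C5–CH3 bond is cut, first to a formyl group and then to C–H. In 12 this is the only free ring position, so the formylation is regiochemically unambiguous. The reduction must take the aldehyde to methyl without touching the ester.

## Other disconnections considered

Alternative 1: Ring B is cut at C1'–C2' and C4'–C5', leading to A1 (methyl 3-oxopentanoate) and A2 (methyl (E)-but-2-enoate). In the forward sense a methoxide-mediated Michael addition of A1 to A2 would be followed by Claisen ring closure to A3 (methyl 3,6-dimethyl-2,4-dioxocyclohexane-1-carboxylate), and dehydrogenation of A3 would give 12 itself.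
- In its favour: cheap feedstocks, robust anionic chemistry without organometallic reagents, and every ring B carbon placed unambiguously.
- Against it here: a separate aromatisation is needed. Both oxygens emerge as free hydroxyls, so the C6' methyl ether and the C4' protecting group must be introduced by selective reactions, the chelated and hindered hydroxyl being the one to methylate. The carboxyl arrives as a di-ortho-substituted methyl ester whose hydrolysis calls for forcing base.
- Comparison: because 12 can be bought, the annulation would only reproduce a purchasable compound. A ring B acid could then be reached from 12 in about three operations (protection of the C4' oxygen, O-methylation, saponification), against six steps to 11. On step count and on the precedent of the individual reactions this alternative is the better. The chosen plan is the better on two structural points: it delivers the free acid directly, avoiding the hindered saponification, and it differentiates the two oxygens by construction.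

Alternative 2: Ring A (numbered as above) is cut at C2–C3, C4–C5 and C1–C2, leading to A4 (2,3-dimethylcyclobut-2-en-1-one) and A5 (triisopropyl(prop-1-yn-1-yloxy)silane). On heating, A4 would open to its vinylketene valence isomer and add to A5. A second ring opening and a six-electron electrocyclisation would then close ring A and give A6 (2,4,5-trimethyl-3-(triisopropylsilyloxy)phenol). This is a Danheiser benzannulation.
- In its favour: one pericyclic cascade fixes three methyl groups and two oxygens on ring A, and the oxygens come out differentiated (silyl ether on the C4 oxygen, free hydroxyl on C2).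
- Against it here: A4 and A5 each need their own preparation. C1 is left as C–H, so the ester carbon must still be introduced ortho to the free hydroxyl and the silyl group removed before 16 is reached. Ring A is also not where the difficulty of the target lies.
- Comparison: the chosen plan reaches 16 in two steps from 12, and the oxygen differentiation the benzannulation offers is present in 16 at no cost through hydrogen bonding of the C2 hydroxyl. On regiochemical certainty the two are equal. The alternative is the better only in not depending on electrophilic substitution at a crowded, ester-deactivated ring carbon. On step economy the chosen plan is clearly ahead, and ring B would remain to be solved.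

Alternative 3: Ring B is cut at C2'–C3' and C1'–C6' with the depside ester already in place. The partners are A7 (methyl 4-(but-2-ynoyloxy)-2-hydroxy-3,5,6-trimethylbenzoate) and A8 (1,1-dimethoxy-2-methyl-3-(trimethylsilyloxy)buta-1,3-diene), a Brassard-type ketene acetal diene. A [4+2] cycloaddition in which the CH2 terminus of A8 bonds to the β-carbon of the ynoate, followed by loss of one methoxy group as the alcohol and of the silyl group, would give A9, which is identical with 19.
- In its favour: it is highly convergent. The ester bond is made on an unhindered ynoic acid derivative rather than on a di-ortho-substituted benzoic acid. The OCH3/OH differentiation is built into the diene, and the product lies one step from the target.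
- Against it here: a β-methyl ynoate is a sluggish dienophile. A8 is fully substituted at its ketene acetal terminus and labile to heat and protic groups. The free C2 hydroxyl of A7 would consume diene by silyl transfer unless masked. Conjugate addition without ring closure is a plausible competing course.
- Comparison: on step economy and ease of ester formation this alternative is the better. Regiocontrol is of the same kind in both plans, polar direction by an oxygen substituent. The chosen plan rests on a reaction class that is documented for heavily substituted arynes, whereas the cycloaddition would have to succeed with the least reactive class of partners and with all of ring A at stake.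

Key step: step 6

Remark on the chemistry: a 2-magnesiated aryl triflate may lose triflate even at −78 °C, so CH3MgCl is kept in excess in the flask before the exchange reagent is added; ring A is numbered C1 (CO2CH3), C2 (OH), C3, C4 (O-acyl), C5, C6 throughout.

## Steps

Step 1
Reactants: 1 2-methylresorcinol
Product: 2 3-methoxy-2-methylphenol
Conditions: CH3I (1.0 equiv), K2CO3 (1.0 equiv), acetone, reflux
Reagents that add atoms: iodomethane, CI
Why: Williamson ether synthesis on a symmetrical diol, so there is no regiochemical issue; limiting the alkylating agent favours the mono-ether, which is separated from diol and diether by its intermediate acidity and polarity.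

Step 2
Reactants: 2 3-methoxy-2-methylphenol
Product: 3 (3-methoxy-2-methylphenoxy)triisopropylsilane
Conditions: i-Pr3SiCl, imidazole, DMF, rt
Reagents that add atoms: chlorotriisopropylsilane, CC(C)[Si](Cl)(C(C)C)C(C)C
Why: Imidazole-promoted O-silylation of a phenol; the triisopropylsilyl group is chosen because it survives Grignard reagents, peroxymonosulfate and triflic anhydride and because its bulk shields the neighbouring ring position in steps 3 and 4.

Step 3
Reactants: 3 (3-methoxy-2-methylphenoxy)triisopropylsilane
Product: 5 3-methoxy-4-methyl-5-(triisopropylsilyloxy)phenol, via arylboronic pinacol ester 4 (not isolated)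
Conditions: [Ir(OMe)(cod)]2 (cat.), 4,4'-di-tert-butyl-2,2'-bipyridine (cat.), B2pin2, THF, 80 °C; then KHSO5 (as 2KHSO5·KHSO4·K2SO4), acetone/H2O, rt
Reagents that add atoms: potassium peroxymonosulfate, [K+].[O-]S(=O)(=O)OO (oxygen of the new hydroxyl); bis(pinacolato)diboron, CC1(C)OB(OC1(C)C)B1OC(C)(C)C(C)(C)O1 (boron and pinacol of 4 only)
Why: Iridium-catalysed aromatic C–H borylation is governed by sterics, and of the three ring C–H bonds of 3 only the one meta to both oxygens has no ortho substituent; peroxymonosulfate then converts C–B into C–O by 1,2-aryl migration from boron to oxygen in the same flask.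

Step 4
Reactants: 5 3-methoxy-4-methyl-5-(triisopropylsilyloxy)phenol
Product: 6 2-iodo-3-methoxy-4-methyl-5-(triisopropylsilyloxy)phenol
Conditions: N-iodosuccinimide (1.0 equiv), CH2Cl2, −40 → 0 °C, dark
Reagents that add atoms: N-iodosuccinimide, O=C1CCC(=O)N1I
Why: Electrophilic aromatic iodination of a phloroglucinol-type ring; both free positions are ortho to the hydroxyl, but C6 is wedged against the triisopropylsilyloxy group (pushed towards it by the C4 methyl) while C2 lies next to the small methoxy group, so substitution should go to C2. One equivalent at low temperature limits di-iodination.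

Step 5
Reactants: 6 2-iodo-3-methoxy-4-methyl-5-(triisopropylsilyloxy)phenol
Product: 7 2-iodo-3-methoxy-4-methyl-5-(triisopropylsilyloxy)phenyl trifluoromethanesulfonate
Conditions: (CF3SO2)2O, pyridine, CH2Cl2, 0 °C
Reagents that add atoms: trifluoromethanesulfonic anhydride, O=S(=O)(OS(=O)(=O)C(F)(F)F)C(F)(F)F
Why: O-Sulfonylation of a phenol with triflic anhydride and an amine base; the aryl iodide, the methyl ether and the silyl ether are inert under these conditions.

Step 6
Reactants: 7 2-iodo-3-methoxy-4-methyl-5-(triisopropylsilyloxy)phenyl trifluoromethanesulfonate
Product: 11 2-methoxy-3,6-dimethyl-4-(triisopropylsilyloxy)benzoic acid, via magnesiated aryl triflate 8 (not isolated), via 3-methoxyaryne 9 (not isolated), via methylated arylmagnesium chloride 10 (not isolated)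
Conditions: CH3MgCl (3 equiv), THF, −78 °C; i-PrMgCl·LiCl (1.05 equiv) added slowly, −78 → 0 °C; CO2 (dry gas), −20 °C → rt; cold 1 M HCl work-up
Reagents that add atoms: methylmagnesium chloride, C[Mg]Cl; carbon dioxide, O=C=O; isopropylmagnesium chloride, CC(C)[Mg]Cl (magnesium of 8 only)
Why: Iodine–magnesium exchange at the iodide, which is activated by the flanking triflyloxy and methoxy groups, gives 8, and β-elimination of magnesium triflate from 8 releases aryne 9 with the strained bond between C1' and C2'. CH3MgCl then adds across this bond (carbomagnesiation): methyl goes to C2', the terminus remote from the C6' methoxy group, because the inductively withdrawing C6'–O bond distorts the aryne so that C2' is the more electrophilic carbon and the negative charge develops at C1', where it is stabilised by that bond and by OCH3→Mg chelation. The resulting di-ortho-substituted arylmagnesium 10 is carboxylated at C1' by CO2, and acidic work-up gives 11. The closest known reaction type is aryne generation from 2-iodoaryl sulfonates by iodine–magnesium exchange, followed by addition of a magnesium nucleophile and electrophilic quench of the new arylmagnesium, together with Grignard addition–carboxylation of 3-alkoxyarynes. No ring is closed and no stereocentre is formed. Two selectivities are needed: regioselectivity of the addition, secured by the methoxy group next to C1' with only hydrogen at C3' on the other flank, and transfer of methyl rather than isopropyl, secured by keeping CH3MgCl in excess throughout while a near-stoichiometric amount of the exchange reagent is added slowly at −78 °C. The silyl ether and the methyl ether are inert to both Grignard reagents, so the two ring oxygens stay differentiated.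

Step 7
Reactants: 12 methyl 2,4-dihydroxy-3,6-dimethylbenzoate
Product: 14 methyl 5-formyl-2,4-dihydroxy-3,6-dimethylbenzoate, via aryl chloro(methoxy)methane 13 (not isolated)
Conditions: Cl2CHOCH3, TiCl4, CH2Cl2, 0 °C → rt; then ice/H2O
Reagents that add atoms: dichloromethyl methyl ether, COC(Cl)Cl (formyl carbon; chlorine and methoxy of 13 only); water, O (formyl oxygen)
Why: Rieche formylation; C5 is the only unsubstituted ring carbon, ortho to the C4 hydroxyl and para to the C2 hydroxyl, and titanium bound to the phenol oxygen delivers the electrophile to it. Hydrolysis of 13 on work-up unmasks the aldehyde.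

Step 8
Reactants: 14 methyl 5-formyl-2,4-dihydroxy-3,6-dimethylbenzoate
Product: 16 methyl 2,4-dihydroxy-3,5,6-trimethylbenzoate, via hydroxymethyl arene 15 (not isolated)
Conditions: Et3SiH (3 equiv), CF3CO2H, CH2Cl2, rt
Reagents that add atoms: none
Why: Ionic hydrogenation; hydride transfer to the protonated aldehyde gives 15, which ionises in acid to a benzylic cation stabilised by the ortho and para hydroxyls and takes up a second hydride to give the methyl group. The ester and the phenols are not reduced.

Step 9
Reactants: 11 2-methoxy-3,6-dimethyl-4-(triisopropylsilyloxy)benzoic acid; 16 methyl 2,4-dihydroxy-3,5,6-trimethylbenzoate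
Product: 18 methyl 2-hydroxy-4-[2-methoxy-3,6-dimethyl-4-(triisopropylsilyloxy)benzoyloxy]-3,5,6-trimethylbenzoate, via mixed trifluoroacetic anhydride 17 (not isolated)
Conditions: (CF3CO)2O, toluene, 0 °C → rt; aq. NaHCO3 work-up
Reagents that add atoms: trifluoroacetic anhydride, O=C(OC(=O)C(F)(F)F)C(F)(F)F (trifluoroacetyl group of 17 only)
Why: Classical depside esterification through a mixed anhydride; 17 ionises readily to a linear, electron-rich acylium ion, the pathway by which di-ortho-substituted benzoic acids esterify, and this small electrophile can reach the C4 oxygen between its two methyl groups. The C2 hydroxyl is tied up in a hydrogen bond to the ester and is the poorer nucleophile, and ring A has no free carbon for C-acylation.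

Step 10
Reactants: 18 methyl 2-hydroxy-4-[2-methoxy-3,6-dimethyl-4-(triisopropylsilyloxy)benzoyloxy]-3,5,6-trimethylbenzoate
Product: 19 methyl 2-hydroxy-4-(4-hydroxy-2-methoxy-3,6-dimethylbenzoyloxy)-3,5,6-trimethylbenzoate
Conditions: n-Bu4NF, AcOH, THF, 0 °C
Reagents that add atoms: none
Why: Fluoride cleavage of an aryl silyl ether, driven by the strength of the Si–F bond; acetic acid buffering protonates the liberated phenoxide at once, so the depside ester is exposed to neither acyl migration nor cleavage.

Step 11
Reactants: 19 methyl 2-hydroxy-4-(4-hydroxy-2-methoxy-3,6-dimethylbenzoyloxy)-3,5,6-trimethylbenzoate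
Product: 20 methyl 4-(3-chloro-4-hydroxy-6-methoxy-2,5-dimethylbenzoyloxy)-2-hydroxy-3,5,6-trimethylbenzoate
Conditions: N-chlorosuccinimide (1.0 equiv), CH3CN, 0 °C → rt, dark
Reagents that add atoms: N-chlorosuccinimide, O=C1CCC(=O)N1Cl
Why: Electrophilic aromatic chlorination; C3' is the only aromatic C–H of 19, ortho to the C4' hydroxyl and para to the C6' methoxy group. Ring A is fully substituted and deactivated by its ester and acyloxy groups, and one equivalent of reagent in the dark guards against ipso and benzylic chlorination.

## Compound list

1 | 2-methylresorcinol (2-methylbenzene-1,3-diol) | Cc1c(O)cccc1O | starting material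
2 | 3-methoxy-2-methylphenol | COc1cccc(O)c1C | intermediate
3 | (3-methoxy-2-methylphenoxy)triisopropylsilane | COc1cccc(O[Si](C(C)C)(C(C)C)C(C)C)c1C | intermediate
4 | 2-[3-methoxy-4-methyl-5-(triisopropylsilyloxy)phenyl]-4,4,5,5-tetramethyl-1,3,2-dioxaborolane (formed in the flask) | COc1cc(B2OC(C)(C)C(C)(C)O2)cc(O[Si](C(C)C)(C(C)C)C(C)C)c1C | intermediate
5 | 3-methoxy-4-methyl-5-(triisopropylsilyloxy)phenol | COc1cc(O)cc(O[Si](C(C)C)(C(C)C)C(C)C)c1C | intermediate
6 | 2-iodo-3-methoxy-4-methyl-5-(triisopropylsilyloxy)phenol | COc1c(I)c(O)cc(O[Si](C(C)C)(C(C)C)C(C)C)c1C | intermediate
7 | 2-iodo-3-methoxy-4-methyl-5-(triisopropylsilyloxy)phenyl trifluoromethanesulfonate | COc1c(I)c(OS(=O)(=O)C(F)(F)F)cc(O[Si](C(C)C)(C(C)C)C(C)C)c1C | intermediate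
8 | chloro[2-methoxy-3-methyl-4-(triisopropylsilyloxy)-6-(trifluoromethylsulfonyloxy)phenyl]magnesium (formed in the flask) | COc1c([Mg]Cl)c(OS(=O)(=O)C(F)(F)F)cc(O[Si](C(C)C)(C(C)C)C(C)C)c1C | intermediate
9 | 3-methoxy-4-methyl-5-(triisopropylsilyloxy)benzyne (formed in the flask) | COC1=C(C)C(O[Si](C(C)C)(C(C)C)C(C)C)=CC#C1 | intermediate
10 | chloro[2-methoxy-3,6-dimethyl-4-(triisopropylsilyloxy)phenyl]magnesium (formed in the flask) | COc1c([Mg]Cl)c(C)cc(O[Si](C(C)C)(C(C)C)C(C)C)c1C | intermediate
11 | 2-methoxy-3,6-dimethyl-4-(triisopropylsilyloxy)benzoic acid | COc1c(C(=O)O)c(C)cc(O[Si](C(C)C)(C(C)C)C(C)C)c1C | intermediate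
12 | methyl 2,4-dihydroxy-3,6-dimethylbenzoate | COC(=O)c1c(C)cc(O)c(C)c1O | starting material
13 | methyl 5-[chloro(methoxy)methyl]-2,4-dihydroxy-3,6-dimethylbenzoate (racemic, formed in the flask) | COC(=O)c1c(C)c(C(Cl)OC)c(O)c(C)c1O | intermediate
14 | methyl 5-formyl-2,4-dihydroxy-3,6-dimethylbenzoate | COC(=O)c1c(C)c(C=O)c(O)c(C)c1O | intermediate
15 | methyl 2,4-dihydroxy-5-(hydroxymethyl)-3,6-dimethylbenzoate (formed in the flask) | COC(=O)c1c(C)c(CO)c(O)c(C)c1O | intermediate
16 | methyl 2,4-dihydroxy-3,5,6-trimethylbenzoate | COC(=O)c1c(C)c(C)c(O)c(C)c1O | intermediate
17 | 2-methoxy-3,6-dimethyl-4-(triisopropylsilyloxy)benzoic trifluoroacetic anhydride (formed in the flask) | COc1c(C(=O)OC(=O)C(F)(F)F)c(C)cc(O[Si](C(C)C)(C(C)C)C(C)C)c1C | intermediate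
18 | methyl 2-hydroxy-4-[2-methoxy-3,6-dimethyl-4-(triisopropylsilyloxy)benzoyloxy]-3,5,6-trimethylbenzoate | COC(=O)c1c(C)c(C)c(OC(=O)c2c(C)cc(O[Si](C(C)C)(C(C)C)C(C)C)c(C)c2OC)c(C)c1O | intermediate
19 | methyl 2-hydroxy-4-(4-hydroxy-2-methoxy-3,6-dimethylbenzoyloxy)-3,5,6-trimethylbenzoate | COC(=O)c1c(C)c(C)c(OC(=O)c2c(C)cc(O)c(C)c2OC)c(C)c1O | intermediate
20 | methyl 4-(3-chloro-4-hydroxy-6-methoxy-2,5-dimethylbenzoyloxy)-2-hydroxy-3,5,6-trimethylbenzoate | COC(=O)c1c(C)c(C)c(OC(=O)c2c(C)c(Cl)c(O)c(C)c2OC)c(C)c1O | target

## Step count and least certain steps

Total step count: 11 (one-pot sequences counted once). Longest linear sequence: 9 steps (steps 1–6 and 9–11, from 1 to 20). Ring A is prepared in a two-step branch (steps 7 and 8).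

Step 6 (key step). The most likely failures are transfer of isopropyl instead of methyl to the aryne if elimination outruns consumption of the exchange reagent, addition of 10 to a further molecule of 9 to give biaryl, and attack of a Grignard reagent on the sulfonyl sulfur, which would return the phenoxide of 6. Erosion of regiocontrol is also possible if the C5' methyl twists the methoxy group out of its chelating orientation. The fallback sets out from 7 and replaces the aryne by two chemoselective cross-couplings. Carbonylation at the more reactive C–I bond (Pd(PPh3)2Cl2, CO, benzyl alcohol, Et3N, DMF, 70 °C) should give benzyl 2-methoxy-3-methyl-4-(triisopropylsilyloxy)-6-(trifluoromethylsulfonyloxy)benzoate F1. Suzuki–Miyaura methylation of the triflate (CH3B(OH)2, Pd(dppf)Cl2, K3PO4, dioxane, 90 °C) should then give benzyl 2-methoxy-3,6-dimethyl-4-(triisopropylsilyloxy)benzoate F2. Hydrogenolysis over palladium on carbon (H2, Pd/C, ethyl acetate) returns to the route at 11.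

Step 4. Site selection between the two positions ortho to the hydroxyl rests only on the size difference between methoxy and triisopropylsilyloxy, so partial iodination at C6 or di-iodination may occur. The fallback sets out from 5 and uses directed ortho-metalation. Protection (CH3OCH2Cl, i-Pr2NEt, CH2Cl2) gives triisopropyl[3-methoxy-5-(methoxymethoxy)-2-methylphenoxy]silane F3. Lithiation (n-BuLi, THF, 0 °C) should occur at the carbon between the two coordinating ether oxygens and not next to the bulky, non-coordinating silyl ether, and an I2 quench gives [4-iodo-3-methoxy-5-(methoxymethoxy)-2-methylphenoxy]triisopropylsilane F4. Acetal cleavage (cat. HCl, CH3OH, 40 °C) comes back to the route at 6.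

Step 9. Acyl transfer between a di-ortho-substituted acylating species and a phenol oxygen flanked by two methyl groups may be slow, leaving room for trifluoroacetylation of 16, self-condensation, or acid-induced loss of the silyl group. The fallback sets out from 11 and switches from acid activation to activation of the nucleophile. Neutral conversion with 1-chloro-N,N,2-trimethylprop-1-en-1-amine (CH2Cl2, rt) gives 2-methoxy-3,6-dimethyl-4-(triisopropylsilyloxy)benzoyl chloride F5. F5 is combined with the mono-potassium phenoxide of 16 (KOC(CH3)3, 1.0 equiv, THF, 0 °C → rt), which forms at the more acidic, unchelated C4 hydroxyl, and the sequence comes back to the route at 18.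

Step 11. Over-chlorination is the main concern: ipso attack at methyl-bearing carbons of either electron-rich ring, leading to dearomatised chlorodienones, or benzylic chlorination. The fallback sets out from 11 and installs chlorine before ring A is present. N-Chlorosuccinimide in (CF3)2CHOH should chlorinate the only free ring carbon, para to the methoxy group, to give 3-chloro-6-methoxy-2,5-dimethyl-4-(triisopropylsilyloxy)benzoic acid F6. Coupling with 16 under the conditions of step 9 gives methyl 4-[3-chloro-6-methoxy-2,5-dimethyl-4-(triisopropylsilyloxy)benzoyloxy]-2-hydroxy-3,5,6-trimethylbenzoate F7, and desilylation as in step 10 comes back to the route at 20.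

Further compounds

F1 | step 6 | benzyl 2-methoxy-3-methyl-4-(triisopropylsilyloxy)-6-(trifluoromethylsulfonyloxy)benzoate | COc1c(C(=O)OCc2ccccc2)c(OS(=O)(=O)C(F)(F)F)cc(O[Si](C(C)C)(C(C)C)C(C)C)c1C
F2 | step 6 | benzyl 2-methoxy-3,6-dimethyl-4-(triisopropylsilyloxy)benzoate | COc1c(C(=O)OCc2ccccc2)c(C)cc(O[Si](C(C)C)(C(C)C)C(C)C)c1C
F3 | step 4 | triisopropyl[3-methoxy-5-(methoxymethoxy)-2-methylphenoxy]silane | COCOc1cc(OC)c(C)c(O[Si](C(C)C)(C(C)C)C(C)C)c1
F4 | step 4 | [4-iodo-3-methoxy-5-(methoxymethoxy)-2-methylphenoxy]triisopropylsilane | COCOc1cc(O[Si](C(C)C)(C(C)C)C(C)C)c(C)c(OC)c1I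
F5 | step 9 | 2-methoxy-3,6-dimethyl-4-(triisopropylsilyloxy)benzoyl chloride | COc1c(C(Cl)=O)c(C)cc(O[Si](C(C)C)(C(C)C)C(C)C)c1C
F6 | step 11 | 3-chloro-6-methoxy-2,5-dimethyl-4-(triisopropylsilyloxy)benzoic acid | COc1c(C(=O)O)c(C)c(Cl)c(O[Si](C(C)C)(C(C)C)C(C)C)c1C
F7 | step 11 | methyl 4-[3-chloro-6-methoxy-2,5-dimethyl-4-(triisopropylsilyloxy)benzoyloxy]-2-hydroxy-3,5,6-trimethylbenzoate | COC(=O)c1c(C)c(C)c(OC(=O)c2c(C)c(Cl)c(O[Si](C(C)C)(C(C)C)C(C)C)c(C)c2OC)c(C)c1O
A1 | alternative 1 | methyl 3-oxopentanoate | CCC(=O)CC(=O)OC
A2 | alternative 1 | methyl (E)-but-2-enoate | C/C=C/C(=O)OC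
A3 | alternative 1 | methyl 3,6-dimethyl-2,4-dioxocyclohexane-1-carboxylate (mixture of stereoisomers and enol tautomers) | COC(=O)C1C(C)CC(=O)C(C)C1=O
A4 | alternative 2 | 2,3-dimethylcyclobut-2-en-1-one | CC1=C(C)C(=O)C1
A5 | alternative 2 | triisopropyl(prop-1-yn-1-yloxy)silane | CC#CO[Si](C(C)C)(C(C)C)C(C)C
A6 | alternative 2 | 2,4,5-trimethyl-3-(triisopropylsilyloxy)phenol | Cc1c(C)cc(O)c(C)c1O[Si](C(C)C)(C(C)C)C(C)C
A7 | alternative 3 | methyl 4-(but-2-ynoyloxy)-2-hydroxy-3,5,6-trimethylbenzoate | COC(=O)c1c(C)c(C)c(OC(=O)C#CC)c(C)c1O
A8 | alternative 3 | 1,1-dimethoxy-2-methyl-3-(trimethylsilyloxy)buta-1,3-diene | COC(OC)=C(C)C(=C)O[Si](C)(C)C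
A9 | alternative 3 | methyl 2-hydroxy-4-(4-hydroxy-2-methoxy-3,6-dimethylbenzoyloxy)-3,5,6-trimethylbenzoate | COC(=O)c1c(C)c(C)c(OC(=O)c2c(C)cc(O)c(C)c2OC)c(C)c1O
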